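**Retrosynthetic overview**
1. Target 13 comes from its ring A dimethyl ether 12; the two O-methyl groups at C5 and C7 are removed last.
2. 12 is cut into three components joined in one pot: phenol 7 (ring A, supplies C4a and O1), 2-isopropylacrolein 3 (supplies C4–C3–C2) and 2,4-diformylphloroglucinol 8 (ring C). Bonds made: C4–C4a, C2–ring C and O1–C2.
3. Enabling feature: C2 of the dihydropyran ring (ring B) is bonded to O1 and is benzylic to ring C, ortho to a ring C hydroxyl, so it can pass through the aldehyde and o-quinone methide levels; C4 is a CH2 on C4a next to the O1-bearing C8a. O1–C8a–C4a is therefore a phenol O,C-dinucleophile and C4–C3(iPr)–C2 an α-substituted enal dielectrophile.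
4. Ring order: rings A and C are bought as benzene rings; ring B is the only ring formed, transiently as a lactol and finally by oxa-Michael closure. C3 is set by catalyst-controlled protonation, C2 by equilibration to 2,3-trans.
5. 3 comes from isovaleraldehyde and formaldehyde; 7 from 4-hydroxy-2,6-dimethoxybenzaldehyde and isobutylmagnesium bromide, then oxidation.

Key step: step 4

Assumption: the diamine salt is defined as the enantiomer that protonates the enamine on the face that gives 3S; 4 and 8 are taken as catalogue compounds.

**Step 1**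
Reactants: 1 3-methylbutanal (isovaleraldehyde); 2 formaldehyde (37 % aqueous)
Product: 3 3-methyl-2-methylidenebutanal (2-isopropylacrolein)
Conditions: pyrrolidine (10 mol %), propionic acid (10 mol %), i-PrOH/H2O, 45 °C
Reagents that add atoms: none
Why: Mannich condensation of the aldehyde enamine with formaldehyde and β-elimination of the amine (organocatalytic α-methylenation) should give the α-substituted acrolein, which cannot be methylenated a second time.

**Step 2**
Reactants: 4 4-hydroxy-2,6-dimethoxybenzaldehyde; 5 isobutylmagnesium bromide (2-methylpropylmagnesium bromide)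
Product: 6 4-(1-hydroxy-3-methylbutyl)-3,5-dimethoxyphenol (racemic)
Conditions: i-BuMgBr (3.2 equiv), THF, −20 °C → rt; sat. aq. NH4Cl, 0 °C
Reagents that add atoms: none
Why: Grignard 1,2-addition to the aldehyde after the first equivalent has formed the magnesium phenoxide; the racemic carbinol centre is removed in step 3.

**Step 3**
Reactants: 6 4-(1-hydroxy-3-methylbutyl)-3,5-dimethoxyphenol
Product: 7 1-(4-hydroxy-2,6-dimethoxyphenyl)-3-methylbutan-1-one
Conditions: activated MnO2 (10 equiv), CH2Cl2, rt
Reagents that add atoms: none
Why: heterogeneous MnO2 oxidation is selective for the electron-rich benzylic alcohol and should tolerate the free phenol.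

**Step 4**
Reactants: 7 1-(4-hydroxy-2,6-dimethoxyphenyl)-3-methylbutan-1-one; 3 3-methyl-2-methylidenebutanal; 8 2,4,6-trihydroxybenzene-1,3-dicarbaldehyde (2,4-diformylphloroglucinol)
Product: 12 5-[(2R,3S)-5,7-dimethoxy-6-(3-methylbutanoyl)-3-(propan-2-yl)-3,4-dihydro-2H-chromen-2-yl]-2,4,6-trihydroxybenzene-1,3-dicarbaldehyde, via Michael adduct aldehyde 9 (not isolated), via chroman-2-ol lactol 10 (not isolated), via o-quinone methide 11 (not isolated)
Conditions: a) 7 (1.1 equiv), 3 (1.0 equiv), N1,N1-diethyl-3,3-dimethylbutane-1,2-diamine·TfOH (20 mol %, the enantiomer that delivers the 3S product), CHCl3, 0 °C → rt; b) same flask, 8 (1.3 equiv), NaOAc (1.5 equiv), AcOH, 50 °C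
Reagents that add atoms: none
Why: Proposed new method: the chiral primary amine salt converts 3 into an iminium ion whose CH2 terminus is attacked by the free ring carbon of 7 ortho to its only OH (Friedel–Crafts Michael addition, forming C4–C4a), the resulting enamine is protonated at C3 on one face by the ammonium arm of the catalyst, and hydrolysis gives aldehyde 9, which rests as lactol 10 (6-exo-trig hemiacetalisation); 8 then condenses through its single unsubstituted ring carbon with the aldehyde carbon (Knoevenagel-type, forming C2–ring C) to o-quinone methide 11, and the ring A hydroxyl adds to the methide carbon (oxa-Michael, forming O1–C2). The closest known reaction types are the primary-amine-catalysed Friedel–Crafts conjugate addition/enantioselective protonation of α-substituted acroleins (shown for indoles), the amine-catalysed addition of electron-rich phenols to enals that ends in chroman-2-ols, and the NaOAc/AcOH condensation of 2,4-diformylphloroglucinol with aliphatic aldehydes to o-quinone methides trapped in the same flask; merging them in one pot with a phenol as the first nucleophile is the new element. The only ring closed is ring B, finally by 6-exo-trig oxa-Michael addition onto the exocyclic methide carbon. C3 (S) is set under catalyst control in the enamine protonation, and C2 (R) under substrate control, because the reversible oxa-Michael closure should settle in the chair with the C2 aryl and C3 isopropyl groups both equatorial (2,3-trans). Regioselectivity of ring closure is secured by the two methyl ethers, which leave the hydroxyl para to the acyl group as the only one on ring A (the two ring carbons ortho to it are equivalent); chemoselectivity between the two phloroglucinols is secured by electronics and order of addition, since the electron-rich 7 alone adds to the iminium ion and the acidic, acceptor-substituted 8 is added after 3 is consumed and reacts as the C-nucleophile toward the aldehyde.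

**Step 5**
Reactants: 12 5-[(2R,3S)-5,7-dimethoxy-6-(3-methylbutanoyl)-3-(propan-2-yl)-3,4-dihydro-2H-chromen-2-yl]-2,4,6-trihydroxybenzene-1,3-dicarbaldehyde
Product: 13 5-[(2R,3S)-5,7-dihydroxy-6-(3-methylbutanoyl)-3-(propan-2-yl)-3,4-dihydro-2H-chromen-2-yl]-2,4,6-trihydroxybenzene-1,3-dicarbaldehyde (target)
Conditions: BCl3 (8 equiv), n-Bu4NI (3 equiv), CH2Cl2, −78 → 0 °C; then H2O
Reagents that add atoms: none
Why: Lewis-acid-mediated aryl methyl ether cleavage, in which boron chelated between the C6 carbonyl and each flanking methoxy oxygen activates the O–CH3 bond for SN2 attack by iodide; the reagent pair cleaves primary alkyl aryl ethers only, so the secondary O1–C2 bond, the aldehydes and both stereocentres should survive.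

**Compound list**
1 | 3-methylbutanal (isovaleraldehyde) | CC(C)CC=O | starting material
2 | formaldehyde | C=O | starting material
3 | 3-methyl-2-methylidenebutanal (2-isopropylacrolein) | CC(C)C(=C)C=O | intermediate
4 | 4-hydroxy-2,6-dimethoxybenzaldehyde | COc1cc(O)cc(OC)c1C=O | starting material
5 | isobutylmagnesium bromide | CC(C)C[Mg]Br | starting material
6 | 4-(1-hydroxy-3-methylbutyl)-3,5-dimethoxyphenol (racemic) | COc1cc(O)cc(OC)c1C(O)CC(C)C | intermediate
7 | 1-(4-hydroxy-2,6-dimethoxyphenyl)-3-methylbutan-1-one | COc1cc(O)cc(OC)c1C(=O)CC(C)C | intermediate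
8 | 2,4,6-trihydroxybenzene-1,3-dicarbaldehyde (2,4-diformylphloroglucinol) | O=Cc1c(O)cc(O)c(C=O)c1O | starting material
9 | (2S)-2-[[6-hydroxy-2,4-dimethoxy-3-(3-methylbutanoyl)phenyl]methyl]-3-methylbutanal (not isolated) | CC(C)CC(=O)c1c(OC)cc(O)c(C[C@@H](C(C)C)C=O)c1OC | intermediate
10 | 1-[(3S)-2-hydroxy-5,7-dimethoxy-3-(propan-2-yl)-3,4-dihydro-2H-chromen-6-yl]-3-methylbutan-1-one (lactol, both C2 anomers, not isolated) | CC(C)CC(=O)c1c(OC)cc2c(c1OC)C[C@@H](C(C)C)C(O)O2 | intermediate
11 | 2,4-dihydroxy-5-[(2S)-2-[[6-hydroxy-2,4-dimethoxy-3-(3-methylbutanoyl)phenyl]methyl]-3-methylbutylidene]-6-oxocyclohexa-1,3-diene-1,3-dicarbaldehyde (o-quinone methide, alkene geometry open, not isolated) | CC(C)CC(=O)c1c(OC)cc(O)c(c1OC)C[C@@H](C(C)C)C=C1C(=O)C(C=O)=C(O)C(C=O)=C1O | intermediate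
12 | 5-[(2R,3S)-5,7-dimethoxy-6-(3-methylbutanoyl)-3-(propan-2-yl)-3,4-dihydro-2H-chromen-2-yl]-2,4,6-trihydroxybenzene-1,3-dicarbaldehyde | CC(C)CC(=O)c1c(OC)cc2c(c1OC)C[C@@H](C(C)C)[C@H](c1c(O)c(C=O)c(O)c(C=O)c1O)O2 | intermediate
13 | 5-[(2R,3S)-5,7-dihydroxy-6-(3-methylbutanoyl)-3-(propan-2-yl)-3,4-dihydro-2H-chromen-2-yl]-2,4,6-trihydroxybenzene-1,3-dicarbaldehyde | CC(C)CC(=O)c1c(O)cc2c(c1O)C[C@@H](C(C)C)[C@H](c1c(O)c(C=O)c(O)c(C=O)c1O)O2 | target

**Totals**
Total step count: 5. Longest linear sequence: 4 steps (4 → 6 → 7 → 12 → 13).

**Steps most likely to fail**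

Step 4. The enamine protonation may show poor facial selectivity, because the newly attached ortho-hydroxyl can shuttle the proton to C3 without the catalyst, and the C3 configuration would then be eroded. The fallback sets out from 7. Acid-mediated three-component condensation of 7 with formaldehyde 2 and sodium 4-methylbenzenesulfinate (HCO2H/H2O, rt) should give 1-[4-hydroxy-2,6-dimethoxy-3-[(4-methylphenyl)sulfonylmethyl]phenyl]-3-methylbutan-1-one F1. Mild base (aq. NaHCO3, CH2Cl2, rt) releases the ring A o-quinone methide 3,5-dimethoxy-6-methylidene-4-(3-methylbutanoyl)cyclohexa-2,4-dien-1-one F2, not isolated. F2 is intercepted in the same flask by the enamine from isovaleraldehyde 1 and the enantiomer of α,α-diphenylprolinol trimethylsilyl ether that leads to 3S. This is the known amine-catalysed formal [4+2] addition of aldehydes to o-quinone methides that ends in 3-substituted chroman-2-ols; C3 is then set in a C–C bond formation under steric catalyst control and not by protonation. The product is lactol 10, now isolated, which is carried through the second stage of step 4 (8, NaOAc, AcOH) and comes back to the route at 12.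

Step 5. The Lewis acid may ionise the O1–C2 benzylic ether, so that the ring opens and recloses through either ring A oxygen once the methyl groups are gone, or the cleavage may stall after the first methyl ether. The fallback sets out from 7 and moves the deprotection before the key step. BBr3 (CH2Cl2, −78 °C → rt) on this simple ketone should give 3-methyl-1-(2,4,6-trihydroxyphenyl)butan-1-one F3. The one-pot union of step 4 is then run with F3 in place of 7 and should pass through the unprotected aldehyde F4, the unprotected lactol F5 and the unprotected o-quinone methide F6 to come back to the route directly at 13. Ring-closure regiochemistry then rests on the higher acidity and freedom from chelation of the hydroxyl para to the acyl group, and any 8-acyl isomer would have to be separated.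

Step 2. Addition to the hindered aldehyde, deactivated as its phenoxide, may be sluggish, and the p-hydroxybenzylic carbinol may ionise through a p-quinone methide on work-up. The fallback sets out from 4 and uses a silyl detour. TBSCl and imidazole (DMF, rt) give 4-[tert-butyl(dimethyl)silyl]oxy-2,6-dimethoxybenzaldehyde F7. i-BuMgBr (1.3 equiv, THF, −78 → 0 °C) gives 1-[4-[tert-butyl(dimethyl)silyl]oxy-2,6-dimethoxyphenyl]-3-methylbutan-1-ol F8. Dess–Martin periodinane (CH2Cl2, rt) gives 1-[4-[tert-butyl(dimethyl)silyl]oxy-2,6-dimethoxyphenyl]-3-methylbutan-1-one F9. n-Bu4NF buffered with AcOH (THF, 0 °C) removes the silyl group and comes back to the route at 7.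

**Further compounds**
F1 | step 4 | 1-[4-hydroxy-2,6-dimethoxy-3-[(4-methylphenyl)sulfonylmethyl]phenyl]-3-methylbutan-1-one | CC(C)CC(=O)c1c(OC)cc(O)c(CS(=O)(=O)c2ccc(C)cc2)c1OC
F2 | step 4 | 3,5-dimethoxy-6-methylidene-4-(3-methylbutanoyl)cyclohexa-2,4-dien-1-one (ring A o-quinone methide, not isolated) | C=C1C(=O)C=C(OC)C(C(=O)CC(C)C)=C1OC
F3 | step 5 | 3-methyl-1-(2,4,6-trihydroxyphenyl)butan-1-one | CC(C)CC(=O)c1c(O)cc(O)cc1O
F4 | step 5 | (2S)-2-[[2,4,6-trihydroxy-3-(3-methylbutanoyl)phenyl]methyl]-3-methylbutanal (not isolated) | CC(C)CC(=O)c1c(O)cc(O)c(C[C@@H](C(C)C)C=O)c1O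
F5 | step 5 | 1-[(3S)-2,5,7-trihydroxy-3-(propan-2-yl)-3,4-dihydro-2H-chromen-6-yl]-3-methylbutan-1-one (lactol, not isolated) | CC(C)CC(=O)c1c(O)cc2c(c1O)C[C@@H](C(C)C)C(O)O2
F6 | step 5 | 2,4-dihydroxy-5-[(2S)-3-methyl-2-[[2,4,6-trihydroxy-3-(3-methylbutanoyl)phenyl]methyl]butylidene]-6-oxocyclohexa-1,3-diene-1,3-dicarbaldehyde (o-quinone methide, not isolated) | CC(C)CC(=O)c1c(O)cc(O)c(c1O)C[C@@H](C(C)C)C=C1C(=O)C(C=O)=C(O)C(C=O)=C1O
F7 | step 2 | 4-[tert-butyl(dimethyl)silyl]oxy-2,6-dimethoxybenzaldehyde | COc1cc(O[Si](C)(C)C(C)(C)C)cc(OC)c1C=O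
F8 | step 2 | 1-[4-[tert-butyl(dimethyl)silyl]oxy-2,6-dimethoxyphenyl]-3-methylbutan-1-ol (racemic) | COc1cc(O[Si](C)(C)C(C)(C)C)cc(OC)c1C(O)CC(C)C
F9 | step 2 | 1-[4-[tert-butyl(dimethyl)silyl]oxy-2,6-dimethoxyphenyl]-3-methylbutan-1-one | COc1cc(O[Si](C)(C)C(C)(C)C)cc(OC)c1C(=O)CC(C)C
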